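**Assumption:** (R)-(+)-limonene is the chiral-pool source of the cyclohexane stereocentre (target C1′ = R). The two C8 epimers formed in Step 3 are separable by chromatography.

## Retrosynthetic overview
1. Target ⇒ stereoselective reduction of the C9 ketone of a 5-bromo-2,2,6,6-substituted tetrahydropyran-3-one.
2. That ketone ⇒ tandem HBr conjugate addition and tertiary-OH → Br exchange on a dihydropyranone carrying the trans-diaxial Cl/OH ring.
3. That enone ⇒ Me3Al gem-dimethylation of the Achmatowicz hemiketal. The Achmatowicz step (furan dearomatization) forms the tetrahydropyran ring from a tertiary 2-furylcarbinol.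
4. The carbinol ⇒ 5-methyl-2-furyl nucleophile (from 2-methylfuran) plus the methyl ketone obtained by ozonolysis of limonene chlorohydrin, which comes from (R)-limonene by NCS/H2O.
5. Ring order: the cyclohexane comes from the chiral pool, with the Cl/Br pattern set via the trans-diaxial chlorohydrin. The pyran ring is formed second, in the Achmatowicz step.

## Route

**Step 1**
Reactants: 1, (R)-(+)-limonene
Product: 2, (1S,2S,4R)-2-chloro-1-methyl-4-(prop-1-en-2-yl)cyclohexan-1-ol
Conditions: NCS (1.0 equiv), acetone/H2O 4:1, 0 °C, 3 h
Reagents that add atoms: N-chlorosuccinimide (O=C1CCC(=O)N1Cl); water (O)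
Why: Chlorohydrin formation via a chloronium ion. The more nucleophilic trisubstituted ring alkene reacts in preference to the isopropenyl group. Water opens at the tertiary carbon and Cl ends up on the secondary carbon. The isopropenyl-equatorial half-chair forces trans-diaxial opening, which fixes OH (up) and Cl (down) relative to C4.

**Step 2**
Reactants: 2
Product: 3, 1-[(1R,3S,4S)-3-chloro-4-hydroxy-4-methylcyclohexyl]ethan-1-one
Conditions: (i) O3, CH2Cl2/MeOH 4:1, −78 °C; (ii) Me2S, −78 °C → rt
Reagents that add atoms: ozone ([O-][O+]=O)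
Why: Ozonolysis of the only remaining alkene, giving the methyl ketone. All ring stereocentres are untouched, and the chlorohydrin masks the ring alkene.

**Step 3**
Reactants: 3; 4, 2-methylfuran (Cc1ccco1, cheap furan feedstock)
Product: 5, (1S,2S,4R)-2-chloro-4-[(1S)-1-hydroxy-1-(5-methylfuran-2-yl)ethyl]-1-methylcyclohexan-1-ol
Conditions: 4 + n-BuLi (3.5 equiv), THF, −78 → 0 °C; CeCl3 (3.5 equiv); add 3, −78 → −40 °C; aq. NH4Cl; chromatographic separation of C8 epimers
Reagents that add atoms: none
Why: 1,2-Addition of a 5-methylfuryl organocerium to the methyl ketone. The new quaternary centre C8 is set by Felkin-type facial bias from the adjacent ring stereocentre (modest dr, about 2:1), and the desired (S)-epimer is isolated.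

**Step 4**
Reactants: 5
Product: 6, (2S)-2-[(1R,3S,4S)-3-chloro-4-hydroxy-4-methylcyclohexyl]-6-hydroxy-2,6-dimethyl-2H-pyran-3(6H)-one (C6 epimeric mixture)
Conditions: NBS (1.05 equiv), NaHCO3, NaOAc, THF/H2O 4:1, 0 °C, 30 min
Reagents that add atoms: water (O)
Why: Achmatowicz rearrangement, which dearomatizes the furan and expands it to the tetrahydropyran skeleton: the tertiary carbinol oxygen closes onto the oxidized C5 of the furan. C8 is not touched and keeps its configuration, and the anomeric C12 epimerism is erased in Step 5.

**Step 5**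
Reactants: 6
Product: 7, (2S)-2-[(1R,3S,4S)-3-chloro-4-hydroxy-4-methylcyclohexyl]-2,6,6-trimethyl-2H-pyran-3(6H)-one
Conditions: Me3Al (4 equiv), CH2Cl2, −78 → −20 °C, 2 h
Reagents that add atoms: trimethylaluminium (C[Al](C)C)
Why: Proposed new method: Me3Al converts the hemiketal and ring OH to aluminium alkoxides, ionizes C12–OAl to the cyclic oxocarbenium, and delivers Me to C12 to give the gem-dimethyl ether. The closest known reactions are Lewis-acid C-glycosylation of Achmatowicz pyranones and Reetz gem-dimethylation; no new stereocentre results.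

**Step 6**
Reactants: 7
Product: 8, (2S,5S)-5-bromo-2-[(1R,3S,4S)-4-bromo-3-chloro-4-methylcyclohexyl]-2,6,6-trimethyloxan-3-one
Conditions: HBr (33 wt % in AcOH, 6 equiv), CH2Cl2, −20 → 0 °C, 2 h
Reagents that add atoms: hydrogen bromide (Br), two equivalents incorporated
Why: Proposed new method: the enone takes Br− at C11 by conjugate addition, delivered anti to the bulky C8 cyclohexyl group (syn to C8-Me), and the adduct is configurationally stable in acid because retro-Michael needs base. Simultaneously the tertiary alcohol ionizes with anchimeric assistance from the anti-periplanar axial Cl (chloronium), and Br− captures the tertiary carbon anti to Cl, giving net retention and trans-diaxial Br/Cl. The closest known reactions are HBr conjugate addition to enones and halonium-assisted substitution of β-halo tertiary alcohols; the ketone deactivates the bis-tertiary ether toward acid.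

**Step 7**
Reactants: 8
Product: 9, target (2S,3S,5S)-5-bromo-2-[(1R,3S,4S)-4-bromo-3-chloro-4-methylcyclohexyl]-2,6,6-trimethyloxan-3-ol
Conditions: L-Selectride (1.5 equiv), THF, −78 °C, 1 h; aq. NH4Cl
Reagents that add atoms: none (hydride only)
Why: Bulky hydride reduction of the ketone from the face anti to the C8 cyclohexyl group, which sets the C9-OH cis to the cyclohexyl as in the target; both halides survive at −78 °C.

## Compound list
1 | (R)-(+)-limonene | C=C(C)[C@@H]1CCC(C)=CC1 | starting material
2 | (1S,2S,4R)-2-chloro-1-methyl-4-(prop-1-en-2-yl)cyclohexan-1-ol | C=C(C)[C@@H]1CC[C@](C)(O)[C@@H](Cl)C1 | intermediate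
3 | 1-[(1R,3S,4S)-3-chloro-4-hydroxy-4-methylcyclohexyl]ethan-1-one | CC(=O)[C@@H]1CC[C@](C)(O)[C@@H](Cl)C1 | intermediate
4 | 2-methylfuran | Cc1ccco1 | starting material
5 | (1S,2S,4R)-2-chloro-4-[(1S)-1-hydroxy-1-(5-methylfuran-2-yl)ethyl]-1-methylcyclohexan-1-ol | O[C@@](C)([C@@H]1CC[C@](C)(O)[C@@H](Cl)C1)c1ccc(C)o1 | intermediate
6 | (2S)-2-[(1R,3S,4S)-3-chloro-4-hydroxy-4-methylcyclohexyl]-6-hydroxy-2,6-dimethyl-2H-pyran-3(6H)-one | CC1(O)O[C@@](C)([C@@H]2CC[C@](C)(O)[C@@H](Cl)C2)C(=O)C=C1 | intermediate (C6 unassigned)
7 | (2S)-2-[(1R,3S,4S)-3-chloro-4-hydroxy-4-methylcyclohexyl]-2,6,6-trimethyl-2H-pyran-3(6H)-one | CC1(C)O[C@@](C)([C@@H]2CC[C@](C)(O)[C@@H](Cl)C2)C(=O)C=C1 | intermediate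
8 | (2S,5S)-5-bromo-2-[(1R,3S,4S)-4-bromo-3-chloro-4-methylcyclohexyl]-2,6,6-trimethyloxan-3-one | CC1(C)O[C@@](C)([C@@H]2CC[C@](C)(Br)[C@@H](Cl)C2)C(=O)C[C@@H]1Br | intermediate
9 | (2S,3S,5S)-5-bromo-2-[(1R,3S,4S)-4-bromo-3-chloro-4-methylcyclohexyl]-2,6,6-trimethyloxan-3-ol | CC1(C)O[C@@](C)([C@@H]2CC[C@](C)(Br)[C@@H](Cl)C2)[C@@H](O)C[C@@H]1Br | target

**Total steps:** 7
**Longest linear sequence:** 7 steps (1 → 2 → 3 → 5 → 6 → 7 → 8 → 9)

## Three steps most likely to fail
1. **Step 6 (tandem HBr step).** The C11 epimer ratio and the retentive OH → Br exchange are uncertain, and the bis-tertiary ether could be cleaved. Fallback: build the tetrahydropyran by bromoetherification instead. Add vinylMgBr to ketone 3, epoxidize with VO(acac)2/TBHP, open the terminal epoxide with isobutenylMgBr/CuI to give the diol-alkene, then close with NBS. The chair-like transition state puts Br equatorial, which matches the target C11 configuration.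
2. **Step 5 (Me3Al gem-dimethylation).** It may add to the C9 ketone or fail to ionize the electron-poor hemiketal. Fallback: open the hemiketal to the Z-enedione, methylenate the C12 methyl ketone (Ph3P=CH2), and close the ring by Markovnikov hydroalkoxylation of the isopropenyl group (Co-salen/PhSiH3/N-fluoropyridinium), which gives the gem-dimethyl ether directly.
3. **Step 3 (C8 diastereoselectivity).** The expected dr is low and yield is lost on separation. Fallback: reverse the bond disconnection. Acylate 5-methylfuran with the Weinreb amide of the corresponding acid to make the 2-acylfuran, then add MeMgBr, where the bulky furyl group changes the Felkin bias.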